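**Retrosynthetic overview**
1. Plagiochilin A ⇐ one-pot ester reduction/bis-acetylation of a lactol ester ⇐ ozonolysis of a Δ2-cyclopentene: the dihydropyran is the C2–C3-cleaved five-membered ring of an aromadendrane-type hydroazulene.
2. Spiro-epoxide ⇐ C10 ketone + sulfonium ylide; cyclopentene ester ⇐ allenoate (3+2) annulation across one enone of a meso dienone.
3. Key step: catalytic enantioselective desymmetrisation of meso 8,8-dimethylbicyclo[5.1.0]octa-2,5-dien-4-one, which fixes C1, C5 and the absolute sense of C6/C7 at once.
4. Meso dienone ⇐ double β-elimination of a cyclopropanated 8-oxabicyclo[3.2.1]octenone ⇐ dearomative (4+3) cycloaddition of furan with an oxyallyl cation.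
5. Ring order: seven-membered ring (from furan) → cyclopropane → temporary cyclopentene → epoxide → dihydropyran.

Assumption/numbering: aromadendrane (2,3-seco) numbering is used (C1/C5 ring fusion, C2 acetal, C3 enol-ether CH, C4 bears C15, C6/C7 cyclopropane CH, C10 spiro carbon, C11 CMe2, C14 epoxide CH2); the given SMILES reads as (1R,2R,5R,6S,7S,10S), with H-1, H-5, CMe2, C14 and 2-OAc on one face (β) and the epoxide O on the other (α).

**Step 1**
Reactants: 1 furan; 2 1,1,3,3-tetrabromoacetone
Product: 3 meso-(1R,5S)-8-oxabicyclo[3.2.1]oct-6-en-3-one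
Conditions: Zn–Cu, B(OEt)3, THF, −10 °C → rt; then Zn–Cu, NH4Cl, MeOH, rt
Reagents that add atoms: 1,1,3,3-tetrabromoacetone, O=C(C(Br)Br)C(Br)Br (supplies the C3O bridge; Br removed)
Why: Noyori–Hoffmann oxyallyl-cation (4+3) cycloaddition dearomatises furan and builds the seven-membered carbocycle in one operation, and reductive debromination leaves the meso ketone (bridgeheads necessarily cis).

**Step 2**
Reactants: 3; 4 2,2-diiodopropane
Product: 5 meso-(1R,2R,4S,5S)-3,3-dimethyl-9-oxatricyclo[3.3.1.0^2,4]nonan-7-one (cyclopropane exo, syn to the O bridge)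
Conditions: Et2Zn, 4, CH2Cl2, 0 °C → rt
Reagents that add atoms: 2,2-diiodopropane, CC(C)(I)I (supplies CMe2)
Why: Simmons–Smith (Furukawa/Charette gem-dimethyl variant) cyclopropanation, in which the bridging allylic ether oxygen delivers the zinc carbenoid to the exo face of the strained cis-alkene; the cis ring fusion is inherent and the product stays meso.

**Step 3**
Reactants: 5
Product: 6 meso-(1R,7S)-8,8-dimethylbicyclo[5.1.0]octa-2,5-dien-4-one
Conditions: TMSOTf, Et3N (excess), CH2Cl2, 0 °C → rt; then DBU, rt
Reagents that add atoms: none
Why: Double vinylogous β-elimination (silyl enol ether formation, opening of the oxa-bridge, then loss of silanol from the second enol silane), the same ring-opening that converts oxabicyclo[3.2.1]octenones into tropones; the excess amine keeps the medium basic so the acid-labile cyclopropane is not opened, and no stereocentre changes.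

**Step 4 (key step)**
Reactants: 6 (1.5 equiv, excess recovered); 7 ethyl buta-2,3-dienoate
Product: 8 ethyl (1R,5R,6S,7S)-10-oxo-14-noraromadendra-3,8-dien-15-oate (cis-fused cyclopentene ester on the cyclopropane-fused cycloheptenone)
Conditions: 7 (slow addition), P-phenyl binaphthophosphepine (10 mol%; (S)-catalyst assumed, antipode chosen for the 5R series), toluene, rt
Reagents that add atoms: ethyl buta-2,3-dienoate, C=C=CC(=O)OCC (supplies C2, C3, C4, C15)
Why: Proposed new method: a chiral-phosphine-catalysed Lu (3+2) allenoate annulation used to desymmetrise the meso cross-conjugated dienone — the phosphonium dienolate adds through its α-carbon to one enantiotopic β-carbon (C5) on the face anti to the CMe2 bridge, the resulting C1 enolate closes onto the vinylphosphonium, and proton shift/phosphine loss gives the cis-fused cyclopentene with H-1/H-5 syn to the cyclopropane and C6/C7 fixed in one absolute sense; the closest known reactions are Lu's allenoate–enone (3+2), its asymmetric versions on acyclic enones, and catalytic desymmetrisations of 4,4-disubstituted cyclohexadienones.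

**Step 5**
Reactants: 8
Product: 9 ethyl (1R,5R,6S,7S)-10-oxo-14-noraromadendr-3-en-15-oate
Conditions: [(Ph3P)CuH]6 (Stryker), PhMe, H2O (few equiv), rt
Reagents that add atoms: none
Why: Stryker CuH conjugate reduction removes the remaining enone C8=C9 chemoselectively (enone much faster than the trisubstituted enoate; cyclopropane and ketone untouched), with no new stereocentre.

**Step 6**
Reactants: 9; 10 trimethylsulfonium iodide
Product: 11 ethyl (1R,5R,6S,7S,10S)-10,14-epoxyaromadendr-3-en-15-oate
Conditions: Me3S+ I−, KHMDS, THF, −10 → 0 °C
Reagents that add atoms: trimethylsulfonium iodide, C[S+](C)C.[I-] (supplies C14)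
Why: Corey–Chaykovsky epoxidation, in which dimethylsulfonium methylide adds irreversibly to the C10 ketone from the convex β-face of the cis-fused hydroazulenone (anti to the α-oriented C1–C2 bond) and closes to the spiro-epoxide with C14 β and O α (10S); the low temperature limits C1 epimerisation.

**Step 7**
Reactants: 11
Product: 12 ethyl (1R,5R,6R,7S,10S)-10,14-epoxyaromadendr-2-en-15-oate (C4 epimers, inconsequential)
Conditions: LDA, DMPU, THF, −78 °C; then AcOH, −78 °C
Reagents that add atoms: none
Why: Kinetic deconjugation — γ-deprotonation at C2 gives the extended dienolate, and α-protonation at C4 moves the alkene to C2=C3; the epoxide survives LDA at −78 °C, and C4 becomes sp2 again later.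

**Step 8**
Reactants: 12; 13 ozone
Product: 14 ethyl (1R,5R,6S,7S,10S)-2-hydroxy-2,3:10,14-diepoxy-2,3-secoaromadendr-3-en-15-oate (lactol, anomeric mixture)
Conditions: O3, CH2Cl2, −78 °C; then PPh3, −78 °C → rt
Reagents that add atoms: ozone, [O-][O+]=O (two O atoms)
Why: Ozonolysis cleaves C2=C3, and the resulting formylacetate unit (C3HO–C4H–CO2Et) enolises and closes spontaneously on the C2 aldehyde (iridoid-type hemiacetalisation) under neutral conditions, giving the enol ether C3=C4 in the required direction without exposing the β,γ-epoxy aldehyde to base.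

**Step 9**
Reactants: 14; 15 acetic anhydride
Product: 16 plagiochilin A, (1R,2R,5R,6S,7S,10S)-2,15-diacetoxy-2,3:10,14-diepoxy-2,3-secoaromadendr-3-ene
Conditions: DIBAL-H (5 equiv), CH2Cl2, −78 °C; then pyridine, DMAP, Ac2O, −78 → 0 °C
Reagents that add atoms: acetic anhydride, CC(=O)OC(C)=O (two acetyl groups)
Why: One-pot reductive acetylation (Rychnovsky-type) — DIBAL reduces the vinylogous carbonate ester to the C15 allylic alkoxide while the lactol is held as its aluminium lactolate, and both are acetylated in situ; C2 is set under anomeric control as the axial acetate trans to the C1–C10 bond (2R), with the minor anomer removed by chromatography.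

**Compound list**
1 | furan | c1ccoc1 | starting material
2 | 1,1,3,3-tetrabromopropan-2-one | O=C(C(Br)Br)C(Br)Br | starting material
3 | meso-(1R,5S)-8-oxabicyclo[3.2.1]oct-6-en-3-one | O=C1C[C@@H]2C=C[C@H](C1)O2 | intermediate
4 | 2,2-diiodopropane (available from acetone hydrazone/I2 if not purchased) | CC(C)(I)I | starting material (reagent)
5 | meso-(1R,2R,4S,5S)-3,3-dimethyl-9-oxatricyclo[3.3.1.0^2,4]nonan-7-one | O=C1C[C@@H]2[C@@H]3[C@@H](C3(C)C)[C@H](C1)O2 | intermediate
6 | meso-(1R,7S)-8,8-dimethylbicyclo[5.1.0]octa-2,5-dien-4-one | O=C1C=C[C@@H]2[C@H](C=C1)C2(C)C | intermediate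
7 | ethyl buta-2,3-dienoate | C=C=CC(=O)OCC | starting material
8 | ethyl (1R,5R,6S,7S)-10-oxo-14-noraromadendra-3,8-dien-15-oate | CCOC(=O)C1=CC[C@@H]2[C@H]1[C@@H]1[C@H](C=CC2=O)C1(C)C | intermediate
9 | ethyl (1R,5R,6S,7S)-10-oxo-14-noraromadendr-3-en-15-oate | CCOC(=O)C1=CC[C@@H]2[C@H]1[C@@H]1[C@H](CCC2=O)C1(C)C | intermediate
10 | trimethylsulfonium iodide | C[S+](C)C.[I-] | starting material (reagent)
11 | ethyl (1R,5R,6S,7S,10S)-10,14-epoxyaromadendr-3-en-15-oate | CCOC(=O)C1=CC[C@@H]2[C@H]1[C@@H]1[C@H](CC[C@@]23CO3)C1(C)C | intermediate
12 | ethyl (1R,5R,6R,7S,10S)-10,14-epoxyaromadendr-2-en-15-oate (C4 epimers) | CCOC(=O)C1C=C[C@@H]2[C@H]1[C@@H]1[C@H](CC[C@@]23CO3)C1(C)C | intermediate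
13 | ozone | [O-][O+]=O | starting material (reagent)
14 | ethyl (1R,5R,6S,7S,10S)-2-hydroxy-2,3:10,14-diepoxy-2,3-secoaromadendr-3-en-15-oate (2S anomer shown; mixture) | CCOC(=O)C1=CO[C@H](O)[C@@H]2[C@H]1[C@@H]1[C@H](CC[C@@]23CO3)C1(C)C | intermediate
15 | acetic anhydride | CC(=O)OC(C)=O | starting material (reagent)
16 | plagiochilin A | CC(=O)OCC1=CO[C@H](OC(C)=O)[C@@H]2[C@H]1[C@@H]1[C@H](CC[C@@]23CO3)C1(C)C | target

**Totals**
Total steps: 9. Longest linear sequence: 9 (fully linear from furan).

**Three steps most likely to fail, with fallbacks**
- **Step 4** (unprecedented desymmetrising annulation; risks are low reactivity of the cyclic dienone, α/γ regiochemistry, double annulation and ee). Fallback: separate the two tasks. First desymmetrise 6 by CuH/chiral bisphosphine conjugate reduction, where the enol silane product cannot over-reduce, to give the enantioenriched mono-enone. Then build the cyclopentene stoichiometrically: conjugate addition of the 1-(ethoxycarbonyl)vinyl cuprate anti to CMe2, C1 allylation of the enolate, ring-closing metathesis and C1 equilibration, converging on 9.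
- **Step 9** (the aluminium lactolate may ring-open and over-reduce, or the ester may stop at the aldehyde). Fallback: switch to a protecting-group sequence. Silylate lactol 14 (TBSOTf), reduce the ester with DIBAL, acetylate C15–OH, then exchange the anomeric silyl group for acetate (TBAF/AcOH, then Ac2O/pyridine).
- **Step 6** (facial selectivity at C10 is only argued from shape, and the basic ylide may epimerise C1). Fallback: Wittig methylenation of 9 to the exocyclic alkene, then oxygen delivery chosen to suit the observed bias. DMDO puts O on the more accessible face; NBS/H2O then K2CO3 puts O anti to it. The alkene route therefore reaches the 10S epoxide whichever face proves more accessible.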